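## Retrosynthetic overview

1. Target 29 ⇐ Z-enoate 25 (silyl → acetyl exchange, ester cleavage); 25 ⇐ bicyclic bromide 18 + ynoate 21, where a syn carbocupration forms C12–C13 and sets the Z alkene.
2. 18 ⇐ acyclic (E,E)-trienyl bromide 17 by the proposed iron-hydride-initiated, copper-terminated radical cycloisomerisation. Ring A closes first (C4–C5), then ring B (C10–C9), and the 8(17)-methylene forms in the same step; C5, C9 and C10 follow from C2.
3. 17 ⇐ alkyne 7 by two Zr-catalysed methylaluminations (E alkenes C10=C5 and C8=C9), one Pd coupling (C5–C6) and one oxirane opening (C9–C11).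
4. 7 ⇐ (R)-epichlorohydrin 1 (the only source of chirality, C2) + isopropenyl Grignard 2 + acetylide 4.

Assumption: compounds 1, 2, 4, 10 and 19 are bought. "Dec" in names means the (1R,4aR,7R,8aR)-7-methoxy-5,5,8a-trimethyl-2-methylidenedecahydronaphthalen-1-yl group (rings A and B of the target, attached through labdane C9). Atom labels C1–C17 in the text are labdane numbers. The target is read as an ent-labdane with the C2 methoxy group equatorial.

## Route

Step 1
Reactants: 1 (R)-epichlorohydrin; 2 isopropenylmagnesium bromide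
Product: 3 (2R)-1-chloro-4-methylpent-4-en-2-ol
Conditions: CuI (10 mol%), THF, −40 to −20 °C; then H2O
Reagents that add atoms: none
Why: Copper-catalysed Grignard opening of the epoxide (SN2 at the unsubstituted ring carbon) leaves the stereocentre of 1 untouched, so the future C2 is taken from the chiral pool.

Step 2
Reactants: 3 (2R)-1-chloro-4-methylpent-4-en-2-ol; 4 lithium acetylide–ethylenediamine complex
Product: 6 (4R)-2-methylhept-1-en-6-yn-4-ol, via epoxide 5 (not isolated)
Conditions: 4 (3 equiv), DMSO, 15 °C to rt; then H2O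
Reagents that add atoms: none
Why: Excess acetylide first closes the chlorohydrin to epoxide 5 (intramolecular Williamson reaction) and then opens it at the terminal carbon (SN2 epoxide alkynylation), neither event touching the carbinol stereocentre.

Step 3
Reactants: 6 (4R)-2-methylhept-1-en-6-yn-4-ol
Product: 7 (4R)-4-methoxy-2-methylhept-1-en-6-yne
Conditions: NaH (1.1 equiv), MeI, THF, 0 °C to rt
Reagents that add atoms: iodomethane CI
Why: Williamson ether synthesis, in which NaH in THF deprotonates the alcohol but not the alkyne C–H, installs the C2 methoxy group of the target so that no protecting group is needed.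

Step 4
Reactants: 7 (4R)-4-methoxy-2-methylhept-1-en-6-yne
Product: 9 (1E,4R)-1-iodo-4-methoxy-2,6-dimethylhepta-1,6-diene, via alkenylalane 8 (not isolated)
Conditions: Me3Al (2.5 equiv), Cp2ZrCl2 (0.25 equiv), CH2Cl2, 0 °C to rt; then I2, THF, −30 °C
Reagents that add atoms: trimethylaluminium C[Al](C)C; diiodine II
Why: Negishi zirconium-catalysed carboalumination adds methyl and aluminium syn across the terminal alkyne with aluminium at the terminus, and iodinolysis with retention gives the E vinyl iodide (future C10=C5) while the 1,1-disubstituted alkene does not carbometalate.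

Step 5
Reactants: 9 (1E,4R)-1-iodo-4-methoxy-2,6-dimethylhepta-1,6-diene; 10 (4-bromobut-1-yn-1-yl)trimethylsilane
Product: 12 [(5E,8R)-8-methoxy-6,10-dimethylundeca-5,10-dien-1-yn-1-yl]trimethylsilane, via organozinc bromide 11 (not isolated)
Conditions: 10, Zn dust, LiCl, THF, 50 °C; then 9, Pd(PPh3)4 (3 mol%), THF, rt to 45 °C
Reagents that add atoms: none
Why: Negishi sp3–sp2 cross-coupling forms C5–C6 with retention of the alkene geometry, the silyl cap keeping the alkyne proton away from the zinc reagent.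

Step 6
Reactants: 12 [(5E,8R)-8-methoxy-6,10-dimethylundeca-5,10-dien-1-yn-1-yl]trimethylsilane
Product: 13 (5E,8R)-8-methoxy-6,10-dimethylundeca-5,10-dien-1-yne
Conditions: K2CO3, MeOH, rt
Reagents that add atoms: none
Why: Base-catalysed methanolysis of the alkynyl–silicon bond (protodesilylation) frees the terminal alkyne without touching the alkenes or the ether.

Step 7
Reactants: 13 (5E,8R)-8-methoxy-6,10-dimethylundeca-5,10-dien-1-yne
Product: 16 (3E,7E,10R)-10-methoxy-4,8,12-trimethyltrideca-3,7,12-trien-1-ol, via alkenylalane 14 (not isolated), via lithium alanate 15 (not isolated)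
Conditions: Me3Al (2.5 equiv), Cp2ZrCl2 (0.25 equiv), CH2Cl2, 0 °C to rt; evaporate; n-BuLi, THF/hexane, −78 °C; oxirane, −78 to 0 °C; then H2O
Reagents that add atoms: trimethylaluminium C[Al](C)C; oxirane C1CO1
Why: A second Negishi carboalumination sets the E C8=C9 alkene (the new methyl is C17), and the alkenyl group of the lithium alanate opens oxirane with retention to append C11–C12 as a primary alcohol.

Step 8
Reactants: 16 (3E,7E,10R)-10-methoxy-4,8,12-trimethyltrideca-3,7,12-trien-1-ol
Product: 17 (4R,6E,10E)-13-bromo-4-methoxy-2,6,10-trimethyltrideca-1,6,10-triene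
Conditions: CBr4, PPh3, CH2Cl2, 0 °C
Reagents that add atoms: tetrabromomethane BrC(Br)(Br)Br
Why: Appel bromination (SN2 on the alkoxyphosphonium salt) converts the primary alcohol under neutral conditions and gives a handle for step 11 that, unlike a free hydroxyl, cannot capture the C8 centre in step 9.

Step 9
Reactants: 17 (4R,6E,10E)-13-bromo-4-methoxy-2,6,10-trimethyltrideca-1,6,10-triene
Product: 18 (1R,4aR,7R,8aR)-1-(2-bromoethyl)-7-methoxy-5,5,8a-trimethyl-2-methylidenedecahydronaphthalene
Conditions: Fe(acac)3 (30 mol%), Cu(OAc)2 (2.2 equiv), PhSiH3 (1.5 equiv, slow addition), degassed EtOH/(CH2OH)2 (9:1), 0.01 M, 40 °C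
Reagents that add atoms: none
Why: Proposed new method: an MHAT-initiated, copper-terminated radical cycloisomerisation in which an iron hydride formed from Fe(acac)3 and PhSiH3 in ethanol delivers a hydrogen atom to the unhindered 1,1-disubstituted alkene (trisubstituted alkenes react far more slowly), the tertiary C4 radical closes ring A by 6-endo attack on C5 through a chair with the C2 methoxy group equatorial (an axial methoxy group would sit 1,3-diaxial to a C4 methyl), the C10 radical closes ring B by 6-endo attack on C9 through the chair–chair array (trans ring fusion, C11 equatorial from the E alkene), and the tertiary C8 radical is captured by Cu(OAc)2 and loses a hydrogen of the unhindered C17 methyl by syn β-hydride elimination to give the exocyclic alkene, a second Cu(OAc)2 returning divalent iron to the trivalent state; the closest known reactions are iron-hydride MHAT reductive olefin couplings and radical bicyclisations (same initiation) and the Mn(OAc)3/Cu(OAc)2 oxidative radical polyene cyclisation (same chair–chair propagation and same copper-mediated exo-methylene termination), whose merger into a net isomerisation of an unfunctionalised triene steered by one remote stereocentre is not yet described.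

Step 10
Reactants: 19 tert-butyldimethyl(prop-2-yn-1-yloxy)silane
Product: 21 tert-butyl 4-[(tert-butyldimethylsilyl)oxy]but-2-ynoate, via lithium acetylide 20 (not isolated)
Conditions: n-BuLi, THF, −78 °C; Boc2O, −78 to 0 °C; then H2O
Reagents that add atoms: di-tert-butyl dicarbonate CC(C)(C)OC(=O)OC(=O)OC(C)(C)C
Why: C-acylation of the lithium acetylide with Boc2O gives the tert-butyl ynoate, the hindered ester being chosen because it resists lactonisation in steps 12 and 13.

Step 11
Reactants: 18 (1R,4aR,7R,8aR)-1-(2-bromoethyl)-7-methoxy-5,5,8a-trimethyl-2-methylidenedecahydronaphthalene; 21 tert-butyl 4-[(tert-butyldimethylsilyl)oxy]but-2-ynoate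
Product: 25 tert-butyl (2Z)-3-({[tert-butyl(dimethyl)silyl]oxy}methyl)-5-(Dec)pent-2-enoate, via Grignard reagent 22 (not isolated), via alkylcopper 23 (not isolated), via alkenylcopper 24 (not isolated)
Conditions: Mg, THF, 40 °C; CuBr·SMe2 (1.0 equiv), THF, −40 °C; 21, −78 °C; MeOH, −78 °C
Reagents that add atoms: none
Why: Conjugate addition (syn carbocupration) of the alkylcopper to the ynoate places the alkyl group and copper cis, and protonation of the alkenylcopper at −78 °C with retention leaves the silyloxymethyl group cis to the ester, which is the Z alkene of the target.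

Step 12
Reactants: 25 tert-butyl (2Z)-3-({[tert-butyl(dimethyl)silyl]oxy}methyl)-5-(Dec)pent-2-enoate
Product: 26 tert-butyl (2Z)-3-(hydroxymethyl)-5-(Dec)pent-2-enoate
Conditions: HF·pyridine, pyridine, THF, 0 °C
Reagents that add atoms: none
Why: Fluoride-mediated desilylation under pyridine buffering frees the primary alcohol, while the hindered tert-butyl ester does not lactonise onto the cis hydroxymethyl group at 0 °C and the exocyclic alkene is not protonated.

Step 13
Reactants: 26 tert-butyl (2Z)-3-(hydroxymethyl)-5-(Dec)pent-2-enoate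
Product: 27 tert-butyl (2Z)-3-[(acetyloxy)methyl]-5-(Dec)pent-2-enoate
Conditions: Ac2O, pyridine, DMAP (cat.), CH2Cl2, 0 °C
Reagents that add atoms: acetic anhydride CC(=O)OC(C)=O
Why: DMAP-catalysed O-acetylation (nucleophilic acyl substitution) is much faster than lactonisation of the tert-butyl ester.

Step 14
Reactants: 27 tert-butyl (2Z)-3-[(acetyloxy)methyl]-5-(Dec)pent-2-enoate
Product: 29 (2Z)-3-[(acetyloxy)methyl]-5-[(1R,4aR,7R,8aR)-7-methoxy-5,5,8a-trimethyl-2-methylidenedecahydronaphthalen-1-yl]pent-2-enoic acid, via trimethylsilyl ester 28 (not isolated)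
Conditions: TMSOTf, 2,6-lutidine, CH2Cl2, 0 °C; then pH 5 phosphate buffer
Reagents that add atoms: none
Why: Silyl-triflate-mediated tert-butyl ester cleavage (loss of isobutene from the O-silylated ester) under lutidine buffering avoids protic acid, so the 8(17)-alkene, the allylic acetate and the Z geometry survive, and the silyl ester hydrolyses on aqueous work-up.

## Compound list

1 | (R)-epichlorohydrin, (2R)-2-(chloromethyl)oxirane | ClC[C@H]1CO1 | starting material
2 | isopropenylmagnesium bromide | C=C(C)[Mg]Br | starting material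
3 | (2R)-1-chloro-4-methylpent-4-en-2-ol | C=C(C)C[C@@H](O)CCl | intermediate
4 | lithium acetylide–ethylenediamine complex | [Li]C#C.NCCN | starting material
5 | (2R)-2-(2-methylprop-2-en-1-yl)oxirane | C=C(C)C[C@@H]1CO1 | intermediate
6 | (4R)-2-methylhept-1-en-6-yn-4-ol | C=C(C)C[C@@H](O)CC#C | intermediate
7 | (4R)-4-methoxy-2-methylhept-1-en-6-yne | C=C(C)C[C@@H](OC)CC#C | intermediate
8 | [(1E,4R)-4-methoxy-2,6-dimethylhepta-1,6-dien-1-yl]dimethylalumane | C=C(C)C[C@@H](OC)C/C(C)=C/[Al](C)C | intermediate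
9 | (1E,4R)-1-iodo-4-methoxy-2,6-dimethylhepta-1,6-diene | C=C(C)C[C@@H](OC)C/C(C)=C/I | intermediate
10 | (4-bromobut-1-yn-1-yl)trimethylsilane | C[Si](C)(C)C#CCCBr | starting material
11 | bromo[4-(trimethylsilyl)but-3-yn-1-yl]zinc | C[Si](C)(C)C#CCC[Zn]Br | intermediate
12 | [(5E,8R)-8-methoxy-6,10-dimethylundeca-5,10-dien-1-yn-1-yl]trimethylsilane | C=C(C)C[C@@H](OC)C/C(C)=C/CCC#C[Si](C)(C)C | intermediate
13 | (5E,8R)-8-methoxy-6,10-dimethylundeca-5,10-dien-1-yne | C=C(C)C[C@@H](OC)C/C(C)=C/CCC#C | intermediate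
14 | [(1E,5E,8R)-8-methoxy-2,6,10-trimethylundeca-1,5,10-trien-1-yl]dimethylalumane | C=C(C)C[C@@H](OC)C/C(C)=C/CC/C(C)=C/[Al](C)C | intermediate
15 | lithium butyl[(1E,5E,8R)-8-methoxy-2,6,10-trimethylundeca-1,5,10-trien-1-yl]dimethylaluminate | C=C(C)C[C@@H](OC)C/C(C)=C/CC/C(C)=C/[Al-](C)(C)CCCC.[Li+] | intermediate
16 | (3E,7E,10R)-10-methoxy-4,8,12-trimethyltrideca-3,7,12-trien-1-ol | C=C(C)C[C@@H](OC)C/C(C)=C/CC/C(C)=C/CCO | intermediate
17 | (4R,6E,10E)-13-bromo-4-methoxy-2,6,10-trimethyltrideca-1,6,10-triene | C=C(C)C[C@@H](OC)C/C(C)=C/CC/C(C)=C/CCBr | intermediate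
18 | (1R,4aR,7R,8aR)-1-(2-bromoethyl)-7-methoxy-5,5,8a-trimethyl-2-methylidenedecahydronaphthalene (labdane numbering 2R,5R,9R,10R; trans-decalin, methoxy equatorial) | C=C1CC[C@@H]2C(C)(C)C[C@@H](OC)C[C@@]2(C)[C@@H]1CCBr | intermediate
19 | tert-butyldimethyl(prop-2-yn-1-yloxy)silane | C#CCO[Si](C)(C)C(C)(C)C | starting material
20 | {3-[(tert-butyldimethylsilyl)oxy]prop-1-yn-1-yl}lithium | [Li]C#CCO[Si](C)(C)C(C)(C)C | intermediate
21 | tert-butyl 4-[(tert-butyldimethylsilyl)oxy]but-2-ynoate | CC(C)(C)OC(=O)C#CCO[Si](C)(C)C(C)(C)C | intermediate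
22 | [2-(Dec)ethyl]magnesium bromide | C=C1CC[C@@H]2C(C)(C)C[C@@H](OC)C[C@@]2(C)[C@@H]1CC[Mg]Br | intermediate
23 | [2-(Dec)ethyl]copper | C=C1CC[C@@H]2C(C)(C)C[C@@H](OC)C[C@@]2(C)[C@@H]1CC[Cu] | intermediate
24 | tert-butyl (2E)-3-({[tert-butyl(dimethyl)silyl]oxy}methyl)-2-cuprio-5-(Dec)pent-2-enoate (copper cis to the Dec-ethyl chain) | C=C1CC[C@@H]2C(C)(C)C[C@@H](OC)C[C@@]2(C)[C@@H]1CC/C(CO[Si](C)(C)C(C)(C)C)=C(\[Cu])C(=O)OC(C)(C)C | intermediate
25 | tert-butyl (2Z)-3-({[tert-butyl(dimethyl)silyl]oxy}methyl)-5-(Dec)pent-2-enoate | C=C1CC[C@@H]2C(C)(C)C[C@@H](OC)C[C@@]2(C)[C@@H]1CC/C(=C/C(=O)OC(C)(C)C)CO[Si](C)(C)C(C)(C)C | intermediate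
26 | tert-butyl (2Z)-3-(hydroxymethyl)-5-(Dec)pent-2-enoate | C=C1CC[C@@H]2C(C)(C)C[C@@H](OC)C[C@@]2(C)[C@@H]1CC/C(=C/C(=O)OC(C)(C)C)CO | intermediate
27 | tert-butyl (2Z)-3-[(acetyloxy)methyl]-5-(Dec)pent-2-enoate | C=C1CC[C@@H]2C(C)(C)C[C@@H](OC)C[C@@]2(C)[C@@H]1CC/C(=C/C(=O)OC(C)(C)C)COC(C)=O | intermediate
28 | trimethylsilyl (2Z)-3-[(acetyloxy)methyl]-5-(Dec)pent-2-enoate | C=C1CC[C@@H]2C(C)(C)C[C@@H](OC)C[C@@]2(C)[C@@H]1CC/C(=C/C(=O)O[Si](C)(C)C)COC(C)=O | intermediate
29 | (2Z)-3-[(acetyloxy)methyl]-5-[(1R,4aR,7R,8aR)-7-methoxy-5,5,8a-trimethyl-2-methylidenedecahydronaphthalen-1-yl]pent-2-enoic acid (CNP0155807.1) | C=C1CC[C@@H]2C(C)(C)C[C@@H](OC)C[C@@]2(C)[C@@H]1CC/C(=C/C(=O)O)COC(C)=O | target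

## Step count and risk

Total steps: 14. Longest linear sequence: 13 (steps 1–9 and 11–14; step 10 is a one-step branch).

Three steps most likely to fail:

**Step 9 (the proposed new step).** Likely failure modes are: PhSiH3 reducing Cu(OAc)2 faster than it forms the iron hydride; copper capturing the C4 radical before ring A closes; termination into the ring giving 7-ene or 8-ene isomers; or a low ratio of C2-controlled diastereomers. Fallback with known chemistry, setting out from 16 and coming back at 18: Dess–Martin periodinane oxidises 16 to (3E,7E,10R)-10-methoxy-4,8,12-trimethyltrideca-3,7,12-trienal F1, and NaClO2/NaH2PO4/2-methyl-2-butene takes it on to the trienoic acid F2. ClSO3H in 2-nitropropane at −78 °C, the proton-initiated cationic bicyclisation long used to turn homofarnesic acid into sclareolide, closes rings A and B and traps C8 with the carboxyl group to give the trans-fused 8,12-lactone F3 (methoxy group equatorial in the chair–chair transition state). LiAlH4 opens the lactone to the 8,12-diol F4. Ac2O/pyridine acetylates only the primary hydroxyl to give the hydroxy acetate F5. SOCl2/pyridine at −78 °C eliminates the equatorial tertiary hydroxyl, which is anti-periplanar only to C17 hydrogens, to give the 8(17)-ene acetate F6. K2CO3/MeOH gives the primary alcohol F7, and CBr4/PPh3 as in step 8 gives 18.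

**Step 11.** Grignard formation may be sluggish, or the alkenylcopper may equilibrate through its allenoate form and erode the Z geometry. Fallback, setting out from 18 and coming back at 25: Zn dust/LiCl inserts into 18 to give the alkylzinc bromide F8. Separately, the β-keto ester F9 (from lithiated tert-butyl acetate and methyl [(tert-butyldimethylsilyl)oxy]acetate by Claisen condensation) is converted with Tf2O and aqueous Me4NOH into the (E)-enol triflate F10, in which the triflate is trans to the ester. Pd(PPh3)4-catalysed Negishi coupling of F8 with F10 proceeds with retention and gives 25, the geometry now being fixed by the isolated triflate rather than by a kinetically controlled addition.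

**Step 14.** Silyl triflate or the liberated acid may trigger lactonisation to the butenolide with loss of acetic acid, or migration of the 8(17)-alkene. Fallback, setting out from 25 and coming back at 29, in which the acid is made last by oxidation and no ester is cleaved in the presence of the acetate: DIBAL-H reduces 25 to the allylic alcohol F11. 4-Methoxybenzyl trichloroacetimidate with catalytic PPTS gives the 4-methoxybenzyl ether F12. TBAF gives the alcohol F13 and Ac2O/pyridine the acetate F14. DDQ in CH2Cl2/pH 7 buffer gives the hydroxy acetate F15. Dess–Martin periodinane/NaHCO3 gives the Z-enal F16, and NaClO2/NaH2PO4/2-methyl-2-butene gives 29.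

Further compounds

F1 | step 9 | (3E,7E,10R)-10-methoxy-4,8,12-trimethyltrideca-3,7,12-trienal | C=C(C)C[C@@H](OC)C/C(C)=C/CC/C(C)=C/CC=O
F2 | step 9 | (3E,7E,10R)-10-methoxy-4,8,12-trimethyltrideca-3,7,12-trienoic acid | C=C(C)C[C@@H](OC)C/C(C)=C/CC/C(C)=C/CC(=O)O
F3 | step 9 | (2R,5R,8S,9S,10R)-2-methoxy-13,14,15,16-tetranorlabdan-12,8-olide (lactone oxygen equatorial on C8) | C[C@]13CC[C@@H]2C(C)(C)C[C@@H](OC)C[C@@]2(C)[C@@H]1CC(=O)O3
F4 | step 9 | (2R,5R,8S,9S,10R)-2-methoxy-13,14,15,16-tetranorlabdane-8,12-diol | C[C@]1(O)CC[C@@H]2C(C)(C)C[C@@H](OC)C[C@@]2(C)[C@@H]1CCO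
F5 | step 9 | (2R,5R,8S,9S,10R)-8-hydroxy-2-methoxy-13,14,15,16-tetranorlabdan-12-yl acetate | C[C@]1(O)CC[C@@H]2C(C)(C)C[C@@H](OC)C[C@@]2(C)[C@@H]1CCOC(C)=O
F6 | step 9 | 2-(Dec)ethyl acetate | C=C1CC[C@@H]2C(C)(C)C[C@@H](OC)C[C@@]2(C)[C@@H]1CCOC(C)=O
F7 | step 9 | 2-(Dec)ethanol | C=C1CC[C@@H]2C(C)(C)C[C@@H](OC)C[C@@]2(C)[C@@H]1CCO
F8 | step 11 | bromo[2-(Dec)ethyl]zinc | C=C1CC[C@@H]2C(C)(C)C[C@@H](OC)C[C@@]2(C)[C@@H]1CC[Zn]Br
F9 | step 11 | tert-butyl 4-[(tert-butyldimethylsilyl)oxy]-3-oxobutanoate | CC(C)(C)OC(=O)CC(=O)CO[Si](C)(C)C(C)(C)C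
F10 | step 11 | tert-butyl (2E)-4-[(tert-butyldimethylsilyl)oxy]-3-{[(trifluoromethyl)sulfonyl]oxy}but-2-enoate | CC(C)(C)OC(=O)/C=C(/OS(=O)(=O)C(F)(F)F)CO[Si](C)(C)C(C)(C)C
F11 | step 14 | (2Z)-3-({[tert-butyl(dimethyl)silyl]oxy}methyl)-5-(Dec)pent-2-en-1-ol | C=C1CC[C@@H]2C(C)(C)C[C@@H](OC)C[C@@]2(C)[C@@H]1CC/C(=C/CO)CO[Si](C)(C)C(C)(C)C
F12 | step 14 | tert-butyl({(2Z)-2-[2-(Dec)ethyl]-4-[(4-methoxybenzyl)oxy]but-2-en-1-yl}oxy)dimethylsilane | C=C1CC[C@@H]2C(C)(C)C[C@@H](OC)C[C@@]2(C)[C@@H]1CC/C(=C/COCc1ccc(OC)cc1)CO[Si](C)(C)C(C)(C)C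
F13 | step 14 | (2Z)-2-[2-(Dec)ethyl]-4-[(4-methoxybenzyl)oxy]but-2-en-1-ol | C=C1CC[C@@H]2C(C)(C)C[C@@H](OC)C[C@@]2(C)[C@@H]1CC/C(=C/COCc1ccc(OC)cc1)CO
F14 | step 14 | (2Z)-2-[2-(Dec)ethyl]-4-[(4-methoxybenzyl)oxy]but-2-en-1-yl acetate | C=C1CC[C@@H]2C(C)(C)C[C@@H](OC)C[C@@]2(C)[C@@H]1CC/C(=C/COCc1ccc(OC)cc1)COC(C)=O
F15 | step 14 | (2Z)-2-[2-(Dec)ethyl]-4-hydroxybut-2-en-1-yl acetate | C=C1CC[C@@H]2C(C)(C)C[C@@H](OC)C[C@@]2(C)[C@@H]1CC/C(=C/CO)COC(C)=O
F16 | step 14 | (2Z)-2-[2-(Dec)ethyl]-4-oxobut-2-en-1-yl acetate | C=C1CC[C@@H]2C(C)(C)C[C@@H](OC)C[C@@]2(C)[C@@H]1CC/C(=C/C=O)COC(C)=O
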